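The cyclohexene ring A (C1, C10–C14; briarane numbering) is cut at C1–C10, the bond it shares with the ten-membered ring, and at C11–C12. Both bonds are made in one Diels–Alder reaction between a 1-ethoxy-3-silyloxy diene that carries the C1 methyl and a nitrile (future C2) and (S)-5-silyloxy-5,6-dihydropyran-2-one, whose bought C9 carbinol steers the diene to one face; loss of ethanol in the same flask leaves the C11=C12 alkene, and the lactone carbonyl later becomes the C20 methyl. C10 and quaternary C1 are thus relayed from C9; the remaining centres follow by substrate or reagent control, and ring-closing metathesis forms C5=C6.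

Key step: step 6

Remark: briarane numbering is used for every intermediate (ring A = C1, C10, C11, C12, C13, C14; ten-membered ring = C1–C10; C15 on C1, C16 on C5, C17–C19 lactone, C18 on C17, C20 on C11; β = face of the C15 methyl); TBS = tert-butyldimethylsilyl, TES = triethylsilyl, PMB = 4-methoxybenzyl, Troc = 2,2,2-trichloroethoxycarbonyl, Ipc = isopinocampheyl.

Step 1
Reactants: 1 (S)-but-3-ene-1,2-diol; 2 acryloyl chloride
Product: 3 (S)-2-hydroxybut-3-en-1-yl acrylate
Conditions: 2 (1.0 equiv), 2,4,6-collidine, CH2Cl2, −78 °C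
Reagents that add atoms: none
Why: Esterification of the primary hydroxyl should be much faster than that of the secondary allylic one at low temperature (selective acylation), and the bought stereocentre (future C9) is not touched.

Step 2
Reactants: 3 (S)-2-hydroxybut-3-en-1-yl acrylate
Product: 4 (S)-2-(tert-butyldimethylsilyloxy)but-3-en-1-yl acrylate
Conditions: TBSCl, imidazole, DMF, 0 °C
Reagents that add atoms: tert-butyldimethylsilyl chloride, CC(C)(C)[Si](C)(C)Cl
Why: Standard silylation of a secondary alcohol should protect the future C9 oxygen as an ether that does not chelate and survives the hydride steps.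

Step 3
Reactants: 4 (S)-2-(tert-butyldimethylsilyloxy)but-3-en-1-yl acrylate
Product: 5 (S)-5-(tert-butyldimethylsilyloxy)-5,6-dihydro-2H-pyran-2-one
Conditions: second-generation Grubbs catalyst (5 mol %), CH2Cl2, 40 °C
Reagents that add atoms: none
Why: Ring-closing metathesis of an acrylate with a vinyl group three atoms away should close the six-membered unsaturated lactone with loss of ethylene.

Step 4
Reactants: 6 propionitrile; 7 (E)-3-ethoxyacryloyl chloride
Product: 8 (E)-5-ethoxy-2-methyl-3-oxopent-4-enenitrile (racemic)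
Conditions: 6 (2.1 equiv), LiN(i-Pr)2 (2.1 equiv), THF, −78 °C; then 7; aq. NH4Cl
Reagents that add atoms: none
Why: C-Acylation of lithiated propionitrile by the acid chloride (Claisen-type acylation) should give the β-ketonitrile, the second equivalent of anion absorbing its acidic proton.

Step 5
Reactants: 8 (E)-5-ethoxy-2-methyl-3-oxopent-4-enenitrile
Product: 9 (2E,4E)-3-(tert-butyldimethylsilyloxy)-5-ethoxy-2-methylpenta-2,4-dienenitrile
Conditions: TBSOTf, Et3N, CH2Cl2, 0 °C
Reagents that add atoms: tert-butyldimethylsilyl trifluoromethanesulfonate, CC(C)(C)[Si](C)(C)OS(=O)(=O)C(F)(F)F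
Why: Soft enolisation and O-silylation at the carbon between ketone and nitrile should give the 2-silyloxy diene, the push–pull enol ether settling in the (2E) geometry with the slim nitrile cis to the vinyl group and the methyl cis to the silyloxy group.

Step 6
Reactants: 5 (S)-5-(tert-butyldimethylsilyloxy)-5,6-dihydro-2H-pyran-2-one; 9 (2E,4E)-3-(tert-butyldimethylsilyloxy)-5-ethoxy-2-methylpenta-2,4-dienenitrile
Product: 11 silyl dienol ether lactone (C11=C12 and C13=C14), via cycloadduct 10 (not isolated)
Conditions: toluene, 2,6-di-tert-butyl-4-methylphenol (trace), 110 °C, sealed tube; then DBU, 60 °C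
Reagents that add atoms: none
Why: A thermal normal-electron-demand Diels–Alder reaction (closest known type: cycloaddition of 1-alkoxy-3-silyloxy dienes to α,β-unsaturated lactones followed by β-elimination of the alkoxy group) should join the nucleophilic diene terminus C1 to the lactone β-carbon C10 and C12 to C11, so that ring A is closed in the suprafacial [4+2] mode with the regiochemistry fixed by the polarity of both partners. C10 is set by approach of the diene anti to the pseudoaxial C9 silyloxy group of 5, and quaternary C1 by the endo transition state, in which the outside methyl of the (2E)-diene ends up cis to the lactone ring and the nitrile trans to it. Only the (2E)-isomer of 9, with the linear nitrile in the inside position, can reach the s-cis conformation, which secures that geometry. The C11 and C12 stereocentres of 10 are transient, because DBU removes the acidic C11–H next to the lactone carbonyl and ethoxide leaves from C12 (E1cB), which places the alkene at C11=C12. The step needs endo and facial selectivity, and the compact cis-fused transition state together with the single substituent beside the dienophile should secure both.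

Step 7
Reactants: 11 silyl dienol ether lactone
Product: 13 14α-hydroxy lactone nitrile (14S), via ketone 12 (not isolated)
Conditions: Bu4NF (1.0 equiv), AcOH (1.0 equiv), THF, −78 °C; then LiBH(s-Bu)3, −78 °C
Reagents that add atoms: none
Why: Fluoride should cleave only the silyl dienol ether and kinetic protonation of the dienolate at C13 should give the β,γ-unsaturated ketone, which the bulky hydride then reduces from the equatorial direction anti to the nitrile (ring A is held with the C15 methyl axial by the fused lactone) to the axial 14α-alcohol (stereoselective ketone reduction).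

Step 8
Reactants: 13 14α-hydroxy lactone nitrile
Product: 14 triol nitrile (8-OH, 14-OH, 20-OH; 9-OTBS)
Conditions: LiBH4, MeOH (1 equiv), THF, 0 °C to rt
Reagents that add atoms: none
Why: Borohydride 1,2-reduction of the conjugated lactone should open it to the allylic C20 alcohol and the primary C8 alcohol while nitrile and silyl ether stay intact.

Step 9
Reactants: 14 triol nitrile
Product: 15 20-chloro-8,14-diol nitrile
Conditions: N-chlorosuccinimide, Me2S, CH2Cl2, −20 °C
Reagents that add atoms: N-chlorosuccinimide, O=C1CCC(=O)N1Cl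
Why: The Corey–Kim chlorination should convert only the allylic C20 hydroxyl into the chloride, since the alkoxysulfonium salts of the saturated hydroxyls return the alcohols on work-up.

Step 10
Reactants: 15 20-chloro-8,14-diol nitrile
Product: 16 20-chloro-8,14-bis(triethylsilyloxy) nitrile
Conditions: TESOTf (2.3 equiv), 2,6-lutidine, CH2Cl2, −78 to −20 °C
Reagents that add atoms: triethylsilyl trifluoromethanesulfonate, CC[Si](CC)(CC)OS(=O)(=O)C(F)(F)F
Why: Silylation of both hydroxyls should prevent O-alkylation of the C8 oxygen by the allylic chloride and mask the C14 alcohol (silyl ether formation).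

Step 11
Reactants: 16 20-chloro-8,14-bis(triethylsilyloxy) nitrile
Product: 17 nitrile with C20 methyl
Conditions: LiBHEt3, THF, −78 to 0 °C
Reagents that add atoms: none
Why: SN2 displacement of the primary allylic chloride by hydride should give the C20 methyl group without moving the C11=C12 alkene, the hindered tertiary nitrile being inert at this temperature.

Step 12
Reactants: 17 nitrile with C20 methyl
Product: 18 methyl ketone (C2 acetyl on C1)
Conditions: MeLi, Et2O, 0 °C to rt; then aq. AcOH/NaOAc (pH 5), 0 °C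
Reagents that add atoms: methyllithium, [Li]C; water, O
Why: Addition of methyllithium to the nitrile should stop at the N-lithio ketimine, whose mild hydrolysis gives the ketone (organolithium addition to a nitrile).

Step 13
Reactants: 19 2-methylenepropane-1,3-diol
Product: 20 2-[(tert-butyldimethylsilyloxy)methyl]prop-2-en-1-ol
Conditions: NaH (1.0 equiv), THF, 0 °C; then TBSCl
Reagents that add atoms: tert-butyldimethylsilyl chloride, CC(C)(C)[Si](C)(C)Cl
Why: Monosilylation of the symmetrical diol through its sparingly soluble monosodium alkoxide should give the mono ether.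

Step 14
Reactants: 20 2-[(tert-butyldimethylsilyloxy)methyl]prop-2-en-1-ol
Product: 21 2-[(tert-butyldimethylsilyloxy)methyl]prop-2-enal
Conditions: MnO2, CH2Cl2, rt
Reagents that add atoms: none
Why: MnO2 oxidation of the allylic alcohol should give the enal without touching the silyl ether.

Step 15
Reactants: 18 methyl ketone; 21 2-[(tert-butyldimethylsilyloxy)methyl]prop-2-enal
Product: 22 (4R)-4-hydroxy-2-ketone
Conditions: (−)-Ipc2BCl, Et3N, Et2O, 0 °C; then 21, −78 to −20 °C; H2O2, pH 7 buffer, MeOH
Reagents that add atoms: none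
Why: A boron-mediated aldol reaction of the methyl ketone should form C3–C4, with the Ipc ligands directing the enolate to the Re face of the aldehyde to set C4, reinforced by 1,5-anti induction from the C14 silyloxy group (the antipodal reagent would be used if the sense proved opposite).

Step 16
Reactants: 22 (4R)-4-hydroxy-2-ketone
Product: 23 (2S,4R)-2,4-diol
Conditions: Et2BOMe, NaBH4, THF/MeOH (4:1), −78 °C
Reagents that add atoms: none
Why: In the Narasaka–Prasad reduction external hydride attacks the six-membered boron chelate axially, which should give the 1,3-syn diol and so relay C2 from C4.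

Step 17
Reactants: 23 (2S,4R)-2,4-diol
Product: 24 4-O-Troc carbonate with free 2-OH
Conditions: TrocCl (1.1 equiv), pyridine, CH2Cl2, −20 °C
Reagents that add atoms: 2,2,2-trichloroethyl chloroformate, ClC(=O)OCC(Cl)(Cl)Cl
Why: The allylic C4 hydroxyl is far less hindered than the C2 hydroxyl beside quaternary C1, so that carbonate formation should be selective.

Step 18
Reactants: 24 4-O-Troc carbonate
Product: 25 2-O-acetyl-4-O-Troc derivative
Conditions: Ac2O, Et3N, DMAP (cat.), CH2Cl2, rt
Reagents that add atoms: acetic anhydride, CC(=O)OC(C)=O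
Why: DMAP-catalysed acylation of the remaining hindered secondary hydroxyl should install the C2 acetate of the target.

Step 19
Reactants: 25 2-O-acetyl-4-O-Troc derivative
Product: 26 C8 aldehyde
Conditions: (COCl)2, DMSO, CH2Cl2, −78 to −30 °C; then Et3N
Reagents that add atoms: none
Why: Under Swern conditions a primary triethylsilyl ether is cleaved and oxidised in one operation, which should give the aldehyde while the secondary silyl ethers stay in place.

Step 20
Reactants: 27 4-methoxybenzyl chloride; 28 allyl alcohol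
Product: 29 allyl 4-methoxybenzyl ether
Conditions: NaH, THF, 0 °C; then 27, Bu4NI (cat.), rt
Reagents that add atoms: none
Why: A Williamson ether synthesis between the sodium alkoxide and the benzylic chloride should give the ether.

Step 21
Reactants: 26 C8 aldehyde; 29 allyl 4-methoxybenzyl ether
Product: 30 (7S,8R)-8-hydroxy-7-(4-methoxybenzyloxy) adduct with C6 vinyl group
Conditions: 29, s-BuLi, THF, −78 °C; (+)-Ipc2BOMe; BF3·OEt2; then 26, −78 °C; NaBO3·4H2O, pH 7 buffer
Reagents that add atoms: none
Why: The (Z)-γ-alkoxyallylborane should add through a chair transition state to give the 7,8-syn product, the Ipc ligands and the Felkin–Anh preference of the α-silyloxy aldehyde (matched pair) both directing attack to the Re face and so setting C7 (γ-alkoxyallylboration).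

Step 22
Reactants: 30 (7S,8R)-8-hydroxy-7-(4-methoxybenzyloxy) adduct
Product: 31 C8 ketone
Conditions: Dess–Martin periodinane, NaHCO3, CH2Cl2, 0 °C
Reagents that add atoms: none
Why: Buffered oxidation of the secondary alcohol should give the ketone without epimerising the flanking C7 and C9 centres.

Step 23
Reactants: 31 C8 ketone; 32 (E)-1-methoxy-1-(trimethylsilyloxy)prop-1-ene
Product: 33 aldol adduct (tertiary C8 carbinol, C17–C19 methyl ester)
Conditions: TiCl4, CH2Cl2, −78 °C; then 32
Reagents that add atoms: none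
Why: In this Mukaiyama aldol reaction TiCl4 should chelate the ketone and the C7 benzyl-type ether (the C9 silyl ether does not chelate), so that the ketene acetal attacks from the side of H-7 (Cram chelate control) and sets C8, while C17 is set only in part and is corrected in step 24.

Step 24
Reactants: 33 aldol adduct
Product: 35 γ-lactone diene, via hydroxy ester 34 (not isolated)
Conditions: DDQ, CH2Cl2/pH 7 buffer, 0 °C; then DBU (0.2 equiv), CH2Cl2, rt
Reagents that add atoms: none
Why: Oxidative removal of the 4-methoxybenzyl group frees the C7 hydroxyl, which should lactonise onto the methyl ester, and the base should equilibrate the lactone α-carbon C17 to the epimer with the methyl trans to the bulky C9 branch.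

Step 25
Reactants: 35 γ-lactone diene
Product: 36 macrocycle with (5Z)-alkene
Conditions: second-generation Hoveyda–Grubbs catalyst (20 mol %), 1,4-benzoquinone, toluene (1 mM), 80 °C
Reagents that add atoms: none
Why: Ring-closing metathesis between the 1,1-disubstituted C5 olefin and the C6 vinyl group should close the ten-membered ring, whose size allows only the Z-configured trisubstituted alkene.

Step 26
Reactants: 36 macrocycle
Product: 37 9,14,16-triol (2-OAc, 4-OTroc, 8-OH)
Conditions: HF·pyridine, pyridine, THF, 0 °C to rt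
Reagents that add atoms: none
Why: Fluoride-mediated desilylation should remove the three silyl ethers while carbonate, acetate and lactone survive the buffered acidic medium.

Step 27
Reactants: 37 9,14,16-triol
Product: 38 4-O-Troc derivative of the target
Conditions: Ac2O, pyridine, DMAP (cat.), CH2Cl2, rt
Reagents that add atoms: acetic anhydride, CC(=O)OC(C)=O
Why: Acylation should take the primary C16 and the secondary C9 and C14 hydroxyls, whereas the tertiary C8 hydroxyl does not react under these conditions.

Step 28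
Reactants: 38 4-O-Troc derivative of the target
Product: 39 CNP0226727.2
Conditions: Zn dust, AcOH, THF, rt
Reagents that add atoms: none
Why: Reductive β-elimination of the trichloroethyl carbonate by zinc should free the C4 hydroxyl without touching the four acetates or the lactone.

Compound list
1 | (S)-but-3-ene-1,2-diol | OC[C@@H](O)C=C | starting material
2 | acryloyl chloride | C=CC(Cl)=O | starting material
3 | (S)-2-hydroxybut-3-en-1-yl acrylate | C=CC(=O)OC[C@@H](O)C=C | intermediate
4 | (S)-2-(tert-butyldimethylsilyloxy)but-3-en-1-yl acrylate | C=CC(=O)OC[C@@H](O[Si](C)(C)C(C)(C)C)C=C | intermediate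
5 | (S)-5-(tert-butyldimethylsilyloxy)-5,6-dihydro-2H-pyran-2-one (C8–C11 and C20; silyloxy carbon = C9) | O=C1OC[C@@H](O[Si](C)(C)C(C)(C)C)C=C1 | intermediate
6 | propionitrile | CCC#N | starting material
7 | (E)-3-ethoxyacryloyl chloride | CCO/C=C/C(Cl)=O | starting material
8 | (E)-5-ethoxy-2-methyl-3-oxopent-4-enenitrile (racemic) | CCO/C=C/C(=O)C(C)C#N | intermediate
9 | (2E,4E)-3-(tert-butyldimethylsilyloxy)-5-ethoxy-2-methylpenta-2,4-dienenitrile | N#C/C(C)=C(O[Si](C)(C)C(C)(C)C)\C=C\OCC | intermediate
10 | cycloadduct: δ-lactone (C20 carbonyl, O–C8) cis-fused to ring A at C10–C11; 1β-methyl, 1α-cyano, 9-OTBS, 12β-ethoxy, C13=C14 TBS enol ether | O=C1OC[C@@H](O[Si](C)(C)C(C)(C)C)[C@H]2[C@@H]1[C@@H](OCC)C=C(O[Si](C)(C)C(C)(C)C)[C@]2(C)C#N | intermediate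
11 | silyl dienol ether lactone: C11=C12 conjugated with the lactone, C13=C14 TBS enol ether | O=C1OC[C@@H](O[Si](C)(C)C(C)(C)C)[C@H]2C1=CC=C(O[Si](C)(C)C(C)(C)C)[C@]2(C)C#N | intermediate
12 | 14-oxo lactone nitrile (β,γ-unsaturated ketone, C11=C12) | O=C1OC[C@@H](O[Si](C)(C)C(C)(C)C)[C@H]2C1=CC[C](=O)[C@]2(C)C#N | intermediate
13 | 14α-hydroxy lactone nitrile (14S) | O=C1OC[C@@H](O[Si](C)(C)C(C)(C)C)[C@H]2C1=CC[C@H](O)[C@]2(C)C#N | intermediate
14 | triol nitrile (8-OH, 14α-OH, 20-OH, 9-OTBS) | OC[C@@H](O[Si](C)(C)C(C)(C)C)[C@H]1C(CO)=CC[C@H](O)[C@]1(C)C#N | intermediate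
15 | 20-chloro-8,14-diol nitrile | OC[C@@H](O[Si](C)(C)C(C)(C)C)[C@H]1C(CCl)=CC[C@H](O)[C@]1(C)C#N | intermediate
16 | 20-chloro-8,14-bis(triethylsilyloxy) nitrile | CC[Si](CC)(CC)OC[C@@H](O[Si](C)(C)C(C)(C)C)[C@H]1C(CCl)=CC[C@H](O[Si](CC)(CC)CC)[C@]1(C)C#N | intermediate
17 | nitrile with C20 methyl (8-OTES, 9-OTBS, 14-OTES) | CC[Si](CC)(CC)OC[C@@H](O[Si](C)(C)C(C)(C)C)[C@H]1C(C)=CC[C@H](O[Si](CC)(CC)CC)[C@]1(C)C#N | intermediate
18 | methyl ketone (C2 acetyl on C1) | CC[Si](CC)(CC)OC[C@@H](O[Si](C)(C)C(C)(C)C)[C@H]1C(C)=CC[C@H](O[Si](CC)(CC)CC)[C@]1(C)C(C)=O | intermediate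
19 | 2-methylenepropane-1,3-diol | C=C(CO)CO | starting material
20 | 2-[(tert-butyldimethylsilyloxy)methyl]prop-2-en-1-ol | C=C(CO)CO[Si](C)(C)C(C)(C)C | intermediate
21 | 2-[(tert-butyldimethylsilyloxy)methyl]prop-2-enal | C=C(CO[Si](C)(C)C(C)(C)C)C=O | intermediate
22 | (4R)-4-hydroxy-2-ketone with C5(=CH2)–C16H2OTBS | CC[Si](CC)(CC)OC[C@@H](O[Si](C)(C)C(C)(C)C)[C@H]1C(C)=CC[C@H](O[Si](CC)(CC)CC)[C@]1(C)C(=O)C[C@@H](O)C(=C)CO[Si](C)(C)C(C)(C)C | intermediate
23 | (2S,4R)-2,4-diol | CC[Si](CC)(CC)OC[C@@H](O[Si](C)(C)C(C)(C)C)[C@H]1C(C)=CC[C@H](O[Si](CC)(CC)CC)[C@]1(C)[C@@H](O)C[C@@H](O)C(=C)CO[Si](C)(C)C(C)(C)C | intermediate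
24 | 4-O-Troc carbonate with free 2-OH | CC[Si](CC)(CC)OC[C@@H](O[Si](C)(C)C(C)(C)C)[C@H]1C(C)=CC[C@H](O[Si](CC)(CC)CC)[C@]1(C)[C@@H](O)C[C@@H](OC(=O)OCC(Cl)(Cl)Cl)C(=C)CO[Si](C)(C)C(C)(C)C | intermediate
25 | 2-O-acetyl-4-O-Troc derivative | CC[Si](CC)(CC)OC[C@@H](O[Si](C)(C)C(C)(C)C)[C@H]1C(C)=CC[C@H](O[Si](CC)(CC)CC)[C@]1(C)[C@@H](OC(C)=O)C[C@@H](OC(=O)OCC(Cl)(Cl)Cl)C(=C)CO[Si](C)(C)C(C)(C)C | intermediate
26 | C8 aldehyde | O=C[C@@H](O[Si](C)(C)C(C)(C)C)[C@H]1C(C)=CC[C@H](O[Si](CC)(CC)CC)[C@]1(C)[C@@H](OC(C)=O)C[C@@H](OC(=O)OCC(Cl)(Cl)Cl)C(=C)CO[Si](C)(C)C(C)(C)C | intermediate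
27 | 4-methoxybenzyl chloride | COc1ccc(CCl)cc1 | starting material
28 | allyl alcohol | C=CCO | starting material
29 | allyl 4-methoxybenzyl ether | C=CCOCc1ccc(OC)cc1 | intermediate
30 | (7S,8R)-8-hydroxy-7-(4-methoxybenzyloxy) adduct with C6 vinyl group | C=C[C@H](OCc1ccc(OC)cc1)[C@@H](O)[C@@H](O[Si](C)(C)C(C)(C)C)[C@H]1C(C)=CC[C@H](O[Si](CC)(CC)CC)[C@]1(C)[C@@H](OC(C)=O)C[C@@H](OC(=O)OCC(Cl)(Cl)Cl)C(=C)CO[Si](C)(C)C(C)(C)C | intermediate
31 | C8 ketone | C=C[C@H](OCc1ccc(OC)cc1)C(=O)[C@@H](O[Si](C)(C)C(C)(C)C)[C@H]1C(C)=CC[C@H](O[Si](CC)(CC)CC)[C@]1(C)[C@@H](OC(C)=O)C[C@@H](OC(=O)OCC(Cl)(Cl)Cl)C(=C)CO[Si](C)(C)C(C)(C)C | intermediate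
32 | (E)-1-methoxy-1-(trimethylsilyloxy)prop-1-ene | C/C=C(\OC)O[Si](C)(C)C | starting material
33 | aldol adduct: tertiary C8 carbinol carrying the C17(methyl)–C19 methyl ester (drawn with the C17 configuration of the target) | C=C[C@H](OCc1ccc(OC)cc1)[C@@](O)([C@@H](C)C(=O)OC)[C@@H](O[Si](C)(C)C(C)(C)C)[C@H]1C(C)=CC[C@H](O[Si](CC)(CC)CC)[C@]1(C)[C@@H](OC(C)=O)C[C@@H](OC(=O)OCC(Cl)(Cl)Cl)C(=C)CO[Si](C)(C)C(C)(C)C | intermediate
34 | 7-hydroxy ester (4-methoxybenzyl group removed) | C=C[C@H](O)[C@@](O)([C@@H](C)C(=O)OC)[C@@H](O[Si](C)(C)C(C)(C)C)[C@H]1C(C)=CC[C@H](O[Si](CC)(CC)CC)[C@]1(C)[C@@H](OC(C)=O)C[C@@H](OC(=O)OCC(Cl)(Cl)Cl)C(=C)CO[Si](C)(C)C(C)(C)C | intermediate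
35 | γ-lactone diene (C7–O–C19 lactone, 8-OH, C6 vinyl, C5 methylene) | C=C[C@@H]2OC(=O)[C@H](C)[C@@]2(O)[C@@H](O[Si](C)(C)C(C)(C)C)[C@H]1C(C)=CC[C@H](O[Si](CC)(CC)CC)[C@]1(C)[C@@H](OC(C)=O)C[C@@H](OC(=O)OCC(Cl)(Cl)Cl)C(=C)CO[Si](C)(C)C(C)(C)C | intermediate
36 | macrocycle with (5Z)-alkene (2-OAc, 4-OTroc, 9-OTBS, 14-OTES, 16-OTBS) | CC(C)(C)[Si](C)(C)OC/C1=C/[C@@H]2OC(=O)[C@H](C)[C@@]2(O)[C@@H](O[Si](C)(C)C(C)(C)C)[C@H]2C(C)=CC[C@H](O[Si](CC)(CC)CC)[C@]2(C)[C@@H](OC(C)=O)C[C@H]1OC(=O)OCC(Cl)(Cl)Cl | intermediate
37 | 9,14,16-triol (2-OAc, 4-OTroc, 8-OH) | OC/C1=C/[C@@H]2OC(=O)[C@H](C)[C@@]2(O)[C@@H](O)[C@H]2C(C)=CC[C@H](O)[C@]2(C)[C@@H](OC(C)=O)C[C@H]1OC(=O)OCC(Cl)(Cl)Cl | intermediate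
38 | 4-O-Troc derivative of the target | CC(=O)OC/C1=C/[C@@H]2OC(=O)[C@H](C)[C@@]2(O)[C@@H](OC(C)=O)[C@H]2C(C)=CC[C@H](OC(C)=O)[C@]2(C)[C@@H](OC(C)=O)C[C@H]1OC(=O)OCC(Cl)(Cl)Cl | intermediate
39 | CNP0226727.2 | CC(=O)OC/C1=C/[C@@H]2OC(=O)[C@H](C)[C@@]2(O)[C@@H](OC(C)=O)[C@H]2C(C)=CC[C@H](OC(C)=O)[C@]2(C)[C@@H](OC(C)=O)C[C@H]1O | target

Total step count: 28. Longest linear sequence: 23 steps (steps 1–3, 6–12, 15–19, 21–28).

Steps most likely to fail

Step 6. The push–pull diene with its fully substituted terminus may add too slowly, so that desilylation or polymerisation of 9 outruns the cycloaddition, or the endo preference may erode at the temperature needed. The fallback builds the two bonds one after the other by polar reactions. It sets out from 5 and 9: a TiCl4-promoted Mukaiyama–Michael addition at −78 °C should give the Michael adduct F1 (C1–C10 bond, C1 set through an open transition state). LiN(SiMe3)2 then forms the lactone enolate, which adds to C12 of the β-ethoxy enone and expels ethoxide to give the cis-fused enone F2. Soft enolisation of F2 with TBSOTf and Et3N removes the doubly activated C11–H and returns to the route at 11.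

Step 7. The β,γ-unsaturated ketone 12 may tautomerise to the conjugated C12=C13 enone (proton shuttling by acetate) before the hydride arrives, which would lose the alkene position. The fallback makes 12 by oxidation under neutral conditions instead of by protonation. It sets out from 10 (step 6 stopped before DBU is added): dilute HCl in THF at 0 °C should hydrolyse the enol ether to the β-ethoxy ketone F3; NaBH4 gives the alcohol F4 (either C14 epimer serves; the 14β epimer is drawn); DBU then eliminates ethanol across C11–C12 to give F5, the C14 epimer of 13. Buffered Dess–Martin oxidation of F5 gives 12 free of acid and base, and immediate reduction with LiBH(s-Bu)3 at −78 °C returns to the route at 13.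

Step 25. Oligomerisation through the unhindered C6 vinyl group may outrun ring closure at the hindered 1,1-disubstituted C5 olefin, the more so because the ring must form trans-fused to the lactone. The fallback inverts the order of the two ring constructions, so that the carbocycle is closed on a seco compound without the lactone and the lactone is then annulated onto the ten-membered ketone. It sets out from 31: metathesis under the conditions of step 25 should give the macrocyclic ketone F6; the chelation-controlled Mukaiyama aldol reaction with 32 (TiCl4, −78 °C) gives F7; DDQ and then catalytic DBU remove the 4-methoxybenzyl group and close the lactone, which returns to the route at 36.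

Further compounds
F1 | step 6 | Michael adduct: 9-OTBS lactone carrying at C10 the C1(methyl)(cyano)–C14(=O)–CH=CH–OEt chain | O=C1OC[C@@H](O[Si](C)(C)C(C)(C)C)[C@@H](C1)[C@@](C)(C#N)C(=O)/C=C/OCC
F2 | step 6 | cis-fused enone lactone (C12=C13–C14=O, H at C11) | O=C1OC[C@@H](O[Si](C)(C)C(C)(C)C)[C@H]2[C@@H]1C=CC(=O)[C@]2(C)C#N
F3 | step 7 | 12β-ethoxy-14-oxo lactone nitrile | O=C1OC[C@@H](O[Si](C)(C)C(C)(C)C)[C@H]2[C@@H]1[C@@H](OCC)CC(=O)[C@]2(C)C#N
F4 | step 7 | 12β-ethoxy-14β-hydroxy lactone nitrile | O=C1OC[C@@H](O[Si](C)(C)C(C)(C)C)[C@H]2[C@@H]1[C@@H](OCC)C[C@@H](O)[C@]2(C)C#N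
F5 | step 7 | 14β-hydroxy lactone nitrile (C14 epimer of 13) | O=C1OC[C@@H](O[Si](C)(C)C(C)(C)C)[C@H]2C1=CC[C@@H](O)[C@]2(C)C#N
F6 | step 25 | macrocyclic C8 ketone with (5Z)-alkene and 7-O-(4-methoxybenzyl) group | CC(C)(C)[Si](C)(C)OC/C1=C/[C@H](OCc2ccc(OC)cc2)C(=O)[C@@H](O[Si](C)(C)C(C)(C)C)[C@H]2C(C)=CC[C@H](O[Si](CC)(CC)CC)[C@]2(C)[C@@H](OC(C)=O)C[C@H]1OC(=O)OCC(Cl)(Cl)Cl
F7 | step 25 | macrocyclic aldol adduct (tertiary C8 carbinol, C17–C19 methyl ester) | CC(C)(C)[Si](C)(C)OC/C1=C/[C@H](OCc2ccc(OC)cc2)[C@@](O)([C@@H](C)C(=O)OC)[C@@H](O[Si](C)(C)C(C)(C)C)[C@H]2C(C)=CC[C@H](O[Si](CC)(CC)CC)[C@]2(C)[C@@H](OC(C)=O)C[C@H]1OC(=O)OCC(Cl)(Cl)Cl
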